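**Plan**
- Retrosynthetic cuts, in order: the sulfonate O–S bond that masks the 4'-OH, then O1–C8a of the pyranone, then C2–C3, then C4–C4a.
- Forward: 1,2,3,4-tetramethoxybenzene (1) is acetylated to ketone 2 (C4–C4a). Methyl syringate (3) is tosylated to ester 4. Claisen condensation of 2 with 4 joins C2–C3 and should give 1,3-diketone 5.
- Ring C is the only ring that is built; rings A and B are bought. It closes in step 4 by dehydrogenative coupling of the enol oxygen of 5 with an aryl C–H of ring A to give tosyl flavone 6. Detosylation then gives target 7.
- Enabling feature: in 5 the future C8a is the only hydrogen-bearing carbon of the tetramethoxyaryl ketone (ring A). It is ortho to C4a, para to the C6 methoxy group and ortho to the C8 methoxy group, so the radical cation of ring A is electrophilic there, six atoms away from the enol oxygen.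
- The target has no stereocenter, so there is nothing to control.

Key step: step 4

Remark: 1 is taken as a purchasable compound; 5 is drawn as the diketone although it should exist mainly as its chelated enol; flavone numbering (ring A benzo ring, ring B 2-aryl group, ring C pyranone) is used for all intermediates.

**Step 1**
Reactants: 1 1,2,3,4-tetramethoxybenzene
Product: 2 1-(2,3,4,5-tetramethoxyphenyl)ethanone
Conditions: Ac2O (1.3 equiv), Sc(OTf)3 (10 mol %), MeNO2, 50 °C
Reagents that add atoms: acetic anhydride, CC(=O)OC(C)=O
Why: Friedel–Crafts acylation, in which the two free positions of 1 are equivalent and each is para to one methoxy group and ortho to another, the acetyl group deactivates the ring against a second acylation, and catalytic Sc(OTf)3 with the anhydride should spare the methoxy group that stoichiometric AlCl3 tends to cleave next to the new carbonyl group.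

**Step 2**
Reactants: 3 methyl syringate (methyl 4-hydroxy-3,5-dimethoxybenzoate)
Product: 4 methyl 3,5-dimethoxy-4-[(4-methylphenyl)sulfonyloxy]benzoate
Conditions: TsCl (1.2 equiv), K2CO3 (2 equiv), acetone, reflux
Reagents that add atoms: p-toluenesulfonyl chloride, Cc1ccc(cc1)S(Cl)(=O)=O
Why: O-sulfonylation of a phenoxide, in which the acidic phenol of 3 is deprotonated by K2CO3, the hindered phenoxide still reaches the unhindered sulfonyl chloride in refluxing acetone, and the methyl ester is inert to carbonate in an aprotic solvent.

**Step 3**
Reactants: 2 1-(2,3,4,5-tetramethoxyphenyl)ethanone; 4 methyl 3,5-dimethoxy-4-[(4-methylphenyl)sulfonyloxy]benzoate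
Product: 5 1-(2,3,4,5-tetramethoxyphenyl)-3-[3,5-dimethoxy-4-(tosyloxy)phenyl]propane-1,3-dione
Conditions: LiHMDS (2.5 equiv), THF, −78 °C; then 4 (1.1 equiv), −78 °C → rt; 1 M HCl, 0 °C
Reagents that add atoms: none
Why: Crossed Claisen condensation, in which 4 has no α-hydrogen and can only be the acceptor, the second equivalent of amide base removes the acidic central proton of the product as it forms and so pulls the equilibrium forward, and the aryl sulfonate, screened by two ortho methoxy groups, should withstand the non-nucleophilic base and lithium methoxide at or below room temperature.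

**Step 4**
Reactants: 5 1-(2,3,4,5-tetramethoxyphenyl)-3-[3,5-dimethoxy-4-(tosyloxy)phenyl]propane-1,3-dione
Product: 6 4-(5,6,7,8-tetramethoxy-4-oxo-4H-chromen-2-yl)-2,6-dimethoxyphenyl 4-methylbenzenesulfonate (4'-O-tosyl-3',5,5',6,7,8-hexamethoxyflavone)
Conditions: PhI(O2CCF3)2 (1.1 equiv), (CF3)2CHOH (0.02 M), 0 °C → rt
Reagents that add atoms: none
Why: Proposed new method: PhI(O2CCF3)2 in hexafluoroisopropanol should take one electron from the tetramethoxyaryl ring of 5, the most easily oxidized π system of the molecule, and the arene radical cation formed carries much of its charge at its only C–H carbon, which is para to one methoxy group and ortho to another. The oxygen of the (Z)-enol on the carbon that bears ring B can reach this carbon after rotation about the C3–C4 bond, which the hydrogen-bond-donating solvent eases by loosening the enol chelate, and should add to it in a six-membered closure that is 6-endo with respect to the C4a–C8a π bond (formally an oxa-6π ring closure) and forms O1–C8a and ring C. A second one-electron oxidation and loss of the proton from C8a then restore the aromatic ring A and leave the 4-pyranone, so the step is a net loss of two hydrogens with iodobenzene and trifluoroacetic acid as the spent reagent. The closest known reactions are O–H/aryl C–H cyclizations through arene radical cations under hypervalent iodine, FeCl3 or anodic oxidation (closure of 3-arylpropanols to chromans, dehydrogenative lactonization of biaryl-2-carboxylic acids, closure of alkoxy-substituted α-aryl ketones to benzofurans), whereas the enol oxygen of a 1,3-diketone has not been joined in this way to an aryl C–H carbon ortho to its own carbonyl group. No stereocenter is formed. The step needs attack on ring A at C–H and not on ring B, at a methoxy-bearing carbon or at the central diketone carbon: the tosyloxy group raises the oxidation potential of ring B, an ipso adduct at C–OMe can revert in the acidic non-nucleophilic medium while the C–H adduct is drained by irreversible deprotonation, and the central carbon can reach neither ring because only a four-membered ring would result.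

**Step 5**
Reactants: 6 4-(5,6,7,8-tetramethoxy-4-oxo-4H-chromen-2-yl)-2,6-dimethoxyphenyl 4-methylbenzenesulfonate
Product: 7 4'-hydroxy-3',5,5',6,7,8-hexamethoxyflavone (2-(4-hydroxy-3,5-dimethoxyphenyl)-5,6,7,8-tetramethoxy-4H-chromen-4-one)
Conditions: KOH (6 equiv), MeOH/THF/H2O (2:2:1), 60 °C; then 2 M HCl to pH 1, 60 °C
Reagents that add atoms: none
Why: Alkaline cleavage of an aryl sulfonate by attack of hydroxide at sulfur (S–O cleavage), in which the 4'-phenoxide is a good leaving group because it is conjugated with the pyranone carbonyl group, the methyl ethers are inert, and the closing acid treatment protonates the phenoxide and recloses by cyclodehydration any pyranone ring that hydroxide has opened.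

**Compound list**
1 | 1,2,3,4-tetramethoxybenzene | COc1ccc(OC)c(OC)c1OC | starting material
2 | 1-(2,3,4,5-tetramethoxyphenyl)ethanone | CC(=O)c1cc(OC)c(OC)c(OC)c1OC | intermediate
3 | methyl syringate (methyl 4-hydroxy-3,5-dimethoxybenzoate) | COC(=O)c1cc(OC)c(O)c(OC)c1 | starting material
4 | methyl 3,5-dimethoxy-4-[(4-methylphenyl)sulfonyloxy]benzoate | COC(=O)c1cc(OC)c(OS(=O)(=O)c2ccc(C)cc2)c(OC)c1 | intermediate
5 | 1-(2,3,4,5-tetramethoxyphenyl)-3-[3,5-dimethoxy-4-(tosyloxy)phenyl]propane-1,3-dione | COc1cc(C(=O)CC(=O)c2cc(OC)c(OS(=O)(=O)c3ccc(C)cc3)c(OC)c2)c(OC)c(OC)c1OC | intermediate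
6 | 4-(5,6,7,8-tetramethoxy-4-oxo-4H-chromen-2-yl)-2,6-dimethoxyphenyl 4-methylbenzenesulfonate | COc1cc(-c2cc(=O)c3c(OC)c(OC)c(OC)c(OC)c3o2)cc(OC)c1OS(=O)(=O)c1ccc(C)cc1 | intermediate
7 | 4'-hydroxy-3',5,5',6,7,8-hexamethoxyflavone | COc1cc(-c2cc(=O)c3c(OC)c(OC)c(OC)c(OC)c3o2)cc(OC)c1O | target

Total step count: 5
Longest linear sequence: 4 steps (steps 1, 3, 4, 5 from 1, or steps 2, 3, 4, 5 from 3)

**Steps most likely to fail**

Step 4. Electron transfer from the acyl-substituted ring A may be too slow, so that ligand exchange of the enol at iodine and oxygenation of the central diketone carbon take over. The enol oxygen may also add at the methoxy-bearing ortho carbon, which would lead to oxidative demethylation towards a quinone, and the flavone may be oxidized further. The fallback uses known chemistry, sets out from 2 and returns at 6. Ring bromination of 2 with NBS in MeCN at room temperature, directed to the only free ring position by its ortho and para methoxy groups, should give 1-(2-bromo-3,4,5,6-tetramethoxyphenyl)ethanone F1. Claisen condensation of F1 with 4 under the conditions of step 3 should give 1-(2-bromo-3,4,5,6-tetramethoxyphenyl)-3-[3,5-dimethoxy-4-(tosyloxy)phenyl]propane-1,3-dione F2. An intramolecular Ullmann-type O-arylation of the diketone enolate (CuI, 1,10-phenanthroline, K2CO3, DMF, 100 °C), a known route from 1-(2-bromoaryl)-1,3-diketones to 4H-chromen-4-ones, then closes ring C and gives 6.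

Step 3. The sulfonyl group may be transferred from the phenol oxygen to the enolate or to lithium methoxide, which would strip the protecting group, or the condensation may stall through proton exchange between the enolate and the product. The fallback replaces the ester condensation by an aldol addition and an oxidation, sets out from 2 and returns at 5. Commercial syringaldehyde (4-hydroxy-3,5-dimethoxybenzaldehyde) is tosylated as in step 2 to 4-formyl-2,6-dimethoxyphenyl 4-methylbenzenesulfonate F3. The lithium enolate of 2 (LDA, THF, −78 °C) should add to F3 and, after a cold quench, give racemic 3-hydroxy-1-(2,3,4,5-tetramethoxyphenyl)-3-[3,5-dimethoxy-4-(tosyloxy)phenyl]propan-1-one F4. Oxidation of the secondary alcohol of F4 with 2-iodoxybenzoic acid in EtOAc at 75 °C, which removes the only stereocenter, should give 5.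

Step 1. The Lewis acid may assist loss of the methyl group next to the new carbonyl group, or acylation may be sluggish on a ring whose inner methoxy groups are twisted out of conjugation. The fallback replaces electrophilic substitution by directed ortho-metalation, sets out from 1 and returns at 2. Lithiation of 1 next to a terminal methoxy group (n-BuLi, TMEDA, THF, 0 °C), followed by acylation of the aryllithium with N-methoxy-N-methylacetamide (−78 °C → rt), should give 2 directly; no compound outside the list is formed, hence entry F0.

**Further compounds**
F1 | step 4 | 1-(2-bromo-3,4,5,6-tetramethoxyphenyl)ethanone | CC(=O)c1c(Br)c(OC)c(OC)c(OC)c1OC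
F2 | step 4 | 1-(2-bromo-3,4,5,6-tetramethoxyphenyl)-3-[3,5-dimethoxy-4-(tosyloxy)phenyl]propane-1,3-dione | COc1c(Br)c(C(=O)CC(=O)c2cc(OC)c(OS(=O)(=O)c3ccc(C)cc3)c(OC)c2)c(OC)c(OC)c1OC
F3 | step 3 | 4-formyl-2,6-dimethoxyphenyl 4-methylbenzenesulfonate | COc1cc(C=O)cc(OC)c1OS(=O)(=O)c1ccc(C)cc1
F4 | step 3 | 3-hydroxy-1-(2,3,4,5-tetramethoxyphenyl)-3-[3,5-dimethoxy-4-(tosyloxy)phenyl]propan-1-one (racemic) | COc1cc(C(=O)CC(O)c2cc(OC)c(OS(=O)(=O)c3ccc(C)cc3)c(OC)c2)c(OC)c(OC)c1OC
F0 | step 1 | none | none
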